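## Retrosynthetic overview

1. Target 24 ⇐ δ-lactone 21 by Petasis methylenation (the acid-labile exocyclic enol ether is made last); 21 ⇐ α-hydroxy acid 20 by catalyst-controlled 6-endo bromolactonisation, which forms the oxane ring.
2. 20 ⇐ cyclic carbonate 17 ⇐ open-chain alcohol 13 by the key step: triflation, bromonium formation and cation–olefin closure of the C1–C2 bond of the cyclohexane, ended by the neighbouring tert-butyl carbonate.
3. 13 ⇐ aldehyde 5 + ylide 9 (E-selective Wittig reaction); 5 ⇐ nerol 1 by catalytic enantioselective bromochlorination, so that C3–Br and C4(CH3)–Cl are fixed on the open chain before any ring exists.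
4. Enabling feature: in the cyclohexane the secondary bromide on C3 is vicinal to the C2 methylene, so bromine can bridge to C2. C1 then reaches C2 through a six-membered chair in which C3–Br, C4–Cl and the C1 side chain are all equatorial and the C4 methyl is axial. That is the array of the target; diaxial BrCl addition to a preformed cyclohexene would instead put bromine trans to the side chain.
5. Ring order: cyclohexane together with a temporary 1,3-dioxolan-2-one (step 9), then the oxane as δ-lactone (step 13).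

Key step: step 9

Remark: cyclohexane carbons are numbered C1 (CH bearing the carbinol carbon), C2 (CH2), C3 (CHBr), C4 (CClCH3), C5, C6; in steps 1 and 13 the antipode of the chiral ligand or catalyst is the one that gives the configuration written, both antipodes being accessible.

## Route

Step 1
Reactants: 1 nerol, (2Z)-3,7-dimethylocta-2,6-dien-1-ol
Product: 2 (2S,3S)-2-bromo-3-chloro-3,7-dimethyloct-6-en-1-ol
Conditions: NBS, ClTi(OiPr)3, chiral tridentate Schiff-base ligand (20 mol %), hexanes, −20 °C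
Reagents that add atoms: N-bromosuccinimide, O=C1CCC(=O)N1Br; chlorotitanium triisopropoxide, CC(C)O[Ti](Cl)(OC(C)C)OC(C)C
Why: Catalytic enantioselective bromochlorination of an allylic alcohol: the alkoxide binds to titanium held by the chiral ligand, the bromonium ion forms on the ligand-selected face and chloride is delivered anti to the more substituted carbon C3, which should set (2S,3S) from the Z-alkene and leave the unbound distal alkene untouched.

Step 2
Reactants: 2 (2S,3S)-2-bromo-3-chloro-3,7-dimethyloct-6-en-1-ol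
Product: 3 {[(2S,3S)-2-bromo-3-chloro-3,7-dimethyloct-6-en-1-yl]oxy}(tert-butyl)dimethylsilane
Conditions: TBSCl, imidazole, CH2Cl2, 0 °C
Reagents that add atoms: tert-butyldimethylsilyl chloride, CC(C)(C)[Si](C)(C)Cl
Why: Silyl ether formation at the primary hydroxyl under a mild base that should not close the bromohydrin to an epoxide; no stereocentre is formed.

Step 3
Reactants: 3 {[(2S,3S)-2-bromo-3-chloro-3,7-dimethyloct-6-en-1-yl]oxy}(tert-butyl)dimethylsilane
Product: 5 (4S,5S)-5-bromo-6-[(tert-butyldimethylsilyl)oxy]-4-chloro-4-methylhexanal, via ozonide 4 (not isolated)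
Conditions: O3, CH2Cl2, −78 °C; then PPh3, −78 → 23 °C
Reagents that add atoms: ozone, [O-][O+]=O
Why: Ozonolysis of the only alkene with reductive work-up cleaves off acetone under neutral conditions, so the two halogen-bearing stereocentres should stay untouched.

Step 4
Reactants: 6 ethyl (triphenylphosphoranylidene)acetate; 7 prenyl bromide, 1-bromo-3-methylbut-2-ene
Product: 9 ethyl 5-methyl-2-(triphenylphosphoranylidene)hex-4-enoate, via phosphonium bromide 8 (not isolated)
Conditions: CHCl3, reflux; then 1 M aq NaOH, CH2Cl2, 23 °C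
Reagents that add atoms: none
Why: C-alkylation of a stabilised phosphorus ylide by an allylic bromide (SN2 at the primary carbon) followed by deprotonation of the phosphonium salt; no stereocentre is formed.

Step 5
Reactants: 5 (4S,5S)-5-bromo-6-[(tert-butyldimethylsilyl)oxy]-4-chloro-4-methylhexanal; 9 ethyl 5-methyl-2-(triphenylphosphoranylidene)hex-4-enoate
Product: 10 ethyl (2E,6S,7S)-7-bromo-8-[(tert-butyldimethylsilyl)oxy]-6-chloro-6-methyl-2-(3-methylbut-2-en-1-yl)oct-2-enoate
Conditions: toluene, 60 °C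
Reagents that add atoms: none
Why: Wittig olefination with an α-substituted ester-stabilised ylide, which should place the ester trans to the aldehyde chain (E) under neutral conditions that spare the β-bromo chloride.

Step 6
Reactants: 10 ethyl (2E,6S,7S)-7-bromo-8-[(tert-butyldimethylsilyl)oxy]-6-chloro-6-methyl-2-(3-methylbut-2-en-1-yl)oct-2-enoate
Product: 11 (2E,6S,7S)-7-bromo-8-[(tert-butyldimethylsilyl)oxy]-6-chloro-6-methyl-2-(3-methylbut-2-en-1-yl)oct-2-en-1-ol
Conditions: i-Bu2AlH (2.3 equiv), CH2Cl2, −78 °C; Rochelle-salt work-up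
Reagents that add atoms: none
Why: 1,2-Reduction of the unsaturated ester to the allylic alcohol with i-Bu2AlH at low temperature, where alkyl halides and the silyl ether are inert and the alkene geometry is kept.

Step 7
Reactants: 11 (2E,6S,7S)-7-bromo-8-[(tert-butyldimethylsilyl)oxy]-6-chloro-6-methyl-2-(3-methylbut-2-en-1-yl)oct-2-en-1-ol
Product: 12 tert-butyl [(2E,6S,7S)-7-bromo-8-[(tert-butyldimethylsilyl)oxy]-6-chloro-6-methyl-2-(3-methylbut-2-en-1-yl)oct-2-en-1-yl] carbonate
Conditions: Boc2O, 1-methylimidazole (cat.), toluene, 23 °C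
Reagents that add atoms: di-tert-butyl dicarbonate, CC(C)(C)OC(=O)OC(=O)OC(C)(C)C
Why: O-Acylation of the allylic alcohol under nucleophilic catalysis installs the carbonate that later serves as the internal oxygen nucleophile.

Step 8
Reactants: 12 tert-butyl [(2E,6S,7S)-7-bromo-8-[(tert-butyldimethylsilyl)oxy]-6-chloro-6-methyl-2-(3-methylbut-2-en-1-yl)oct-2-en-1-yl] carbonate
Product: 13 tert-butyl [(2E,6S,7S)-7-bromo-6-chloro-8-hydroxy-6-methyl-2-(3-methylbut-2-en-1-yl)oct-2-en-1-yl] carbonate
Conditions: HF·pyridine, pyridine, THF, 0 °C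
Reagents that add atoms: none
Why: Fluoride-mediated desilylation under buffered, weakly acidic conditions, chosen so that the freed β-bromo alcohol is not closed to an epoxide and the tert-butyl carbonate survives.

Step 9
Reactants: 13 tert-butyl [(2E,6S,7S)-7-bromo-6-chloro-8-hydroxy-6-methyl-2-(3-methylbut-2-en-1-yl)oct-2-en-1-yl] carbonate
Product: 17 (4R)-4-[(1S,3S,4S)-3-bromo-4-chloro-4-methylcyclohexyl]-4-(3-methylbut-2-en-1-yl)-1,3-dioxolan-2-one, via primary triflate 14 (not isolated), via bromonium ion 15 (not isolated), via dioxolanylium ion 16 (not isolated)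
Conditions: Tf2O, 2,6-di-tert-butyl-4-methylpyridine, CH2Cl2 (0.005 M), −78 °C; then (CF3)2CHOH, −40 → 0 °C; aq NaHCO3
Reagents that add atoms: none
Why: Proposed new method: triflation turns the future C2 (the CH2 next to CHBr) into a nucleofuge and the vicinal bromine displaces it from the back, so the electrophile is a configurationally defined bromonium ion and not a free primary cation; C1 of the (E)-trisubstituted alkene opens it at the unhindered CH2 while the carbonyl oxygen of the tert-butyl carbonate adds to the developing tertiary cation and tert-butyl leaves as 2-methylpropene. The closest known reaction types are cation–olefin cyclisations started by bromonium ions that are generated by neighbouring-group ionisation of bromohydrin esters (shown at tertiary carbon) and solvolytic π-cyclisations of primary alkenyl sulfonates; capture of a primary/secondary bromonium ion at its primary carbon by an alkene with carbonate termination has not been shown. The cyclohexane closes in a 6-endo sense at the bromonium ion (both of its carbons end in the ring; 6-exo with respect to the alkene) and the 1,3-dioxolan-2-one closes 5-exo at the cationic carbon. C1 is set by the chair transition state: backside opening holds the C3–Br bond antiperiplanar to the forming ring bond, hence equatorial, which places Cl equatorial and methyl axial at C4, and the alkene takes the equatorial site, giving the cis-1,3 relation of bromine and side chain. The carbinol carbon is set by antiperiplanar addition of carbon and oxygen across the (E)-alkene, which should turn the olefin geometry fixed in step 5 into the (R) configuration. The step needs attack at CH2 and not at CHBr, secured by the neopentyl-type shielding and inductive deactivation of CHBr by the adjacent C(CH3)Cl, and needs bromine bridging to outrun unassisted π-attack, which the ionising, non-nucleophilic medium and high dilution should favour.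

Step 10
Reactants: 17 (4R)-4-[(1S,3S,4S)-3-bromo-4-chloro-4-methylcyclohexyl]-4-(3-methylbut-2-en-1-yl)-1,3-dioxolan-2-one
Product: 18 (2R)-2-[(1S,3S,4S)-3-bromo-4-chloro-4-methylcyclohexyl]-5-methylhex-4-ene-1,2-diol
Conditions: K2CO3 (0.5 equiv), MeOH, 0 °C
Reagents that add atoms: none
Why: Base-catalysed methanolysis (transesterification) of the cyclic carbonate frees the 1,2-diol; the equatorial ring halides have no antiperiplanar hydrogen for E2 and no stereocentre is touched.

Step 11
Reactants: 18 (2R)-2-[(1S,3S,4S)-3-bromo-4-chloro-4-methylcyclohexyl]-5-methylhex-4-ene-1,2-diol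
Product: 19 (2R)-2-[(1S,3S,4S)-3-bromo-4-chloro-4-methylcyclohexyl]-2-hydroxy-5-methylhex-4-enal
Conditions: SO3·pyridine, DMSO, i-Pr2NEt, CH2Cl2, 0 °C
Reagents that add atoms: none
Why: Parikh–Doering oxidation converts only the primary alcohol into the aldehyde without glycol cleavage, and the quaternary α-carbon cannot epimerise.

Step 12
Reactants: 19 (2R)-2-[(1S,3S,4S)-3-bromo-4-chloro-4-methylcyclohexyl]-2-hydroxy-5-methylhex-4-enal
Product: 20 (2R)-2-[(1S,3S,4S)-3-bromo-4-chloro-4-methylcyclohexyl]-2-hydroxy-5-methylhex-4-enoic acid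
Conditions: NaClO2, NaH2PO4, 2-methylbut-2-ene (excess), t-BuOH/H2O, 0 → 23 °C
Reagents that add atoms: sodium chlorite, [Na+].[O-]Cl=O
Why: Pinnick oxidation of the aldehyde to the acid, with excess 2-methylbut-2-ene scavenging hypochlorous acid so that the prenyl double bond is spared.

Step 13
Reactants: 20 (2R)-2-[(1S,3S,4S)-3-bromo-4-chloro-4-methylcyclohexyl]-2-hydroxy-5-methylhex-4-enoic acid
Product: 21 (3R,5R)-5-bromo-3-[(1S,3S,4S)-3-bromo-4-chloro-4-methylcyclohexyl]-3-hydroxy-6,6-dimethyloxan-2-one
Conditions: 2,4,4,6-tetrabromocyclohexa-2,5-dien-1-one, chiral BINOL-derived bifunctional amidine catalyst (10 mol %), toluene/CH2Cl2, −50 °C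
Reagents that add atoms: 2,4,4,6-tetrabromocyclohexa-2,5-dien-1-one, O=C1C(Br)=CC(Br)(Br)C=C1Br
Why: Catalytic enantioselective bromolactonisation: the carboxylate adds 6-endo at the tertiary alkene carbon (Markovnikov) anti to a bromonium ion whose face is chosen by the catalyst, which should give the (5R) bromide cis to the C3 hydroxyl; the hydrogen bond that holds the α-hydroxyl in the carboxyl plane of the half-chair is expected to reinforce this sense.

Step 14
Reactants: 21 (3R,5R)-5-bromo-3-[(1S,3S,4S)-3-bromo-4-chloro-4-methylcyclohexyl]-3-hydroxy-6,6-dimethyloxan-2-one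
Product: 22 (3R,5R)-5-bromo-3-[(1S,3S,4S)-3-bromo-4-chloro-4-methylcyclohexyl]-6,6-dimethyl-3-[(trimethylsilyl)oxy]oxan-2-one
Conditions: 1-(trimethylsilyl)imidazole, CH2Cl2, 23 °C
Reagents that add atoms: 1-(trimethylsilyl)imidazole, C[Si](C)(C)n1ccnc1
Why: Silylation of the tertiary alcohol with a neutral silyl donor, so that no titanium alkoxide can form next to the carbonyl in the following step.

Step 15
Reactants: 22 (3R,5R)-5-bromo-3-[(1S,3S,4S)-3-bromo-4-chloro-4-methylcyclohexyl]-6,6-dimethyl-3-[(trimethylsilyl)oxy]oxan-2-one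
Product: 23 {[(3R,5R)-5-bromo-3-[(1S,3S,4S)-3-bromo-4-chloro-4-methylcyclohexyl]-6,6-dimethyl-2-methylideneoxan-3-yl]oxy}trimethylsilane
Conditions: Cp2TiMe2 (3 equiv), toluene, 70 °C, dark
Reagents that add atoms: dimethyltitanocene, C[Ti](C)(C1C=CC=C1)C1C=CC=C1
Why: Petasis methylenation: Cp2Ti=CH2 formed on heating adds to the lactone carbonyl and collapses to the enol ether and Cp2Ti=O without acid or base, and the new double bond can only be exocyclic because C3 of the oxane is quaternary.

Step 16
Reactants: 23 {[(3R,5R)-5-bromo-3-[(1S,3S,4S)-3-bromo-4-chloro-4-methylcyclohexyl]-6,6-dimethyl-2-methylideneoxan-3-yl]oxy}trimethylsilane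
Product: 24 (3R,5R)-5-bromo-3-[(1S,3S,4S)-3-bromo-4-chloro-4-methylcyclohexyl]-6,6-dimethyl-2-methylideneoxan-3-ol
Conditions: K2CO3, MeOH, 0 °C; acid-free work-up, Et3N-deactivated silica
Reagents that add atoms: none
Why: Base-catalysed methanolysis of the trimethylsilyl ether, with acid avoided throughout because the product is an enol ether.

## Compound list

1 | nerol, (2Z)-3,7-dimethylocta-2,6-dien-1-ol | CC(C)=CCC/C(C)=C\CO | starting material
2 | (2S,3S)-2-bromo-3-chloro-3,7-dimethyloct-6-en-1-ol | OC[C@H](Br)[C@@](C)(Cl)CCC=C(C)C | intermediate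
3 | {[(2S,3S)-2-bromo-3-chloro-3,7-dimethyloct-6-en-1-yl]oxy}(tert-butyl)dimethylsilane | CC(C)=CCC[C@](C)(Cl)[C@@H](Br)CO[Si](C)(C)C(C)(C)C | intermediate
4 | ozonide (1,2,4-trioxolane) of 3, mixture at the new ring carbon | CC1(C)OOC(CC[C@](C)(Cl)[C@@H](Br)CO[Si](C)(C)C(C)(C)C)O1 | intermediate
5 | (4S,5S)-5-bromo-6-[(tert-butyldimethylsilyl)oxy]-4-chloro-4-methylhexanal | O=CCC[C@](C)(Cl)[C@@H](Br)CO[Si](C)(C)C(C)(C)C | intermediate
6 | ethyl (triphenylphosphoranylidene)acetate | CCOC(=O)C=P(c1ccccc1)(c1ccccc1)c1ccccc1 | starting material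
7 | prenyl bromide, 1-bromo-3-methylbut-2-ene | CC(C)=CCBr | starting material
8 | (1-ethoxy-5-methyl-1-oxohex-4-en-2-yl)triphenylphosphonium bromide | CCOC(=O)C(CC=C(C)C)[P+](c1ccccc1)(c1ccccc1)c1ccccc1.[Br-] | intermediate
9 | ethyl 5-methyl-2-(triphenylphosphoranylidene)hex-4-enoate | CCOC(=O)C(CC=C(C)C)=P(c1ccccc1)(c1ccccc1)c1ccccc1 | intermediate
10 | ethyl (2E,6S,7S)-7-bromo-8-[(tert-butyldimethylsilyl)oxy]-6-chloro-6-methyl-2-(3-methylbut-2-en-1-yl)oct-2-enoate | CCOC(=O)/C(CC=C(C)C)=C/CC[C@](C)(Cl)[C@@H](Br)CO[Si](C)(C)C(C)(C)C | intermediate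
11 | (2E,6S,7S)-7-bromo-8-[(tert-butyldimethylsilyl)oxy]-6-chloro-6-methyl-2-(3-methylbut-2-en-1-yl)oct-2-en-1-ol | OC/C(CC=C(C)C)=C/CC[C@](C)(Cl)[C@@H](Br)CO[Si](C)(C)C(C)(C)C | intermediate
12 | tert-butyl [(2E,6S,7S)-7-bromo-8-[(tert-butyldimethylsilyl)oxy]-6-chloro-6-methyl-2-(3-methylbut-2-en-1-yl)oct-2-en-1-yl] carbonate | CC(C)(C)OC(=O)OC/C(CC=C(C)C)=C/CC[C@](C)(Cl)[C@@H](Br)CO[Si](C)(C)C(C)(C)C | intermediate
13 | tert-butyl [(2E,6S,7S)-7-bromo-6-chloro-8-hydroxy-6-methyl-2-(3-methylbut-2-en-1-yl)oct-2-en-1-yl] carbonate | CC(C)(C)OC(=O)OC/C(CC=C(C)C)=C/CC[C@](C)(Cl)[C@@H](Br)CO | intermediate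
14 | primary triflate of 13 | CC(C)(C)OC(=O)OC/C(CC=C(C)C)=C/CC[C@](C)(Cl)[C@@H](Br)COS(=O)(=O)C(F)(F)F | intermediate
15 | bromonium ion from 14, bromine bridging C7 and C8 of the chain (cation) | CC(C)(C)OC(=O)OC/C(CC=C(C)C)=C/CC[C@](C)(Cl)[C@@H]1C[Br+]1 | intermediate
16 | (4R)-2-tert-butoxy-4-[(1S,3S,4S)-3-bromo-4-chloro-4-methylcyclohexyl]-4-(3-methylbut-2-en-1-yl)-1,3-dioxolan-2-ylium (cation) | CC(C)(C)O[C+]1OC[C@](CC=C(C)C)(O1)[C@H]1CC[C@](C)(Cl)[C@@H](Br)C1 | intermediate
17 | (4R)-4-[(1S,3S,4S)-3-bromo-4-chloro-4-methylcyclohexyl]-4-(3-methylbut-2-en-1-yl)-1,3-dioxolan-2-one | O=C1OC[C@](CC=C(C)C)(O1)[C@H]1CC[C@](C)(Cl)[C@@H](Br)C1 | intermediate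
18 | (2R)-2-[(1S,3S,4S)-3-bromo-4-chloro-4-methylcyclohexyl]-5-methylhex-4-ene-1,2-diol | OC[C@@](O)(CC=C(C)C)[C@H]1CC[C@](C)(Cl)[C@@H](Br)C1 | intermediate
19 | (2R)-2-[(1S,3S,4S)-3-bromo-4-chloro-4-methylcyclohexyl]-2-hydroxy-5-methylhex-4-enal | O=C[C@@](O)(CC=C(C)C)[C@H]1CC[C@](C)(Cl)[C@@H](Br)C1 | intermediate
20 | (2R)-2-[(1S,3S,4S)-3-bromo-4-chloro-4-methylcyclohexyl]-2-hydroxy-5-methylhex-4-enoic acid | OC(=O)[C@@](O)(CC=C(C)C)[C@H]1CC[C@](C)(Cl)[C@@H](Br)C1 | intermediate
21 | (3R,5R)-5-bromo-3-[(1S,3S,4S)-3-bromo-4-chloro-4-methylcyclohexyl]-3-hydroxy-6,6-dimethyloxan-2-one | O=C1OC(C)(C)[C@H](Br)C[C@@]1(O)[C@H]1CC[C@](C)(Cl)[C@@H](Br)C1 | intermediate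
22 | (3R,5R)-5-bromo-3-[(1S,3S,4S)-3-bromo-4-chloro-4-methylcyclohexyl]-6,6-dimethyl-3-[(trimethylsilyl)oxy]oxan-2-one | O=C1OC(C)(C)[C@H](Br)C[C@@]1(O[Si](C)(C)C)[C@H]1CC[C@](C)(Cl)[C@@H](Br)C1 | intermediate
23 | {[(3R,5R)-5-bromo-3-[(1S,3S,4S)-3-bromo-4-chloro-4-methylcyclohexyl]-6,6-dimethyl-2-methylideneoxan-3-yl]oxy}trimethylsilane | C=C1OC(C)(C)[C@H](Br)C[C@@]1(O[Si](C)(C)C)[C@H]1CC[C@](C)(Cl)[C@@H](Br)C1 | intermediate
24 | (3R,5R)-5-bromo-3-[(1S,3S,4S)-3-bromo-4-chloro-4-methylcyclohexyl]-6,6-dimethyl-2-methylideneoxan-3-ol | C=C1OC(C)(C)[C@H](Br)C[C@@]1(O)[C@H]1CC[C@](C)(Cl)[C@@H](Br)C1 | target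

## Step count and risks

Total step count: 16. Longest linear sequence: 15 (steps 1–3 and 5–16; step 4 prepares the ylide).

**1. Step 9 (Proposed new method).** The bromonium ion may hand its bromine to one of the two alkenes. The triflate may also be displaced by the alkene without bromine bridging, through the chair with axial bromine. The carbonate may capture the cation only after bond rotation, which would erode the configuration at the carbinol carbon. The fallback sets out from alcohol 13 and uses two operations of known type. With 4-nitrobenzenesulfonyl chloride, Et3N and catalytic DMAP in CH2Cl2 at 0 °C, 13 should give the isolable tert-butyl [(2E,6S,7S)-7-bromo-6-chloro-6-methyl-2-(3-methylbut-2-en-1-yl)-8-{[(4-nitrophenyl)sulfonyl]oxy}oct-2-en-1-yl] carbonate F1. This is purified and solvolysed slowly at high dilution in (CF3)2CHOH buffered with 2,6-lutidine at 40 °C. Solvolytic π-cyclisation of primary alkenyl arenesulfonates and neighbouring-bromine participation in sulfonate solvolysis are both established. The stationary concentration of cation stays minimal, so intermolecular bromine transfer is suppressed. The same cations 15 and 16 lead back to carbonate 17.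

**2. Step 13.** Facial selection in bromonium formation on the prenyl group may be poor if catalyst and substrate preferences are mismatched. Closure may go 5-exo or through the tertiary hydroxyl, and the bromine donor may oxidatively decarboxylate the α-hydroxy acid. The fallback sets out from acid 20 and replaces the halocyclisation by reagent-controlled epoxidation and bromide opening. Trimethylsilyldiazomethane in toluene/MeOH should give methyl (2R)-2-[(1S,3S,4S)-3-bromo-4-chloro-4-methylcyclohexyl]-2-hydroxy-5-methylhex-4-enoate F2. Shi epoxidation (fructose-derived ketone of the suitable antipode, KHSO5, K2CO3 buffer, MeCN/dimethoxymethane, 0 °C) should give methyl (2R)-2-[(1S,3S,4S)-3-bromo-4-chloro-4-methylcyclohexyl]-3-[(2S)-3,3-dimethyloxiran-2-yl]-2-hydroxypropanoate F3. Li2NiBr4 in THF at 0 °C opens the epoxide at the less substituted carbon with inversion, to methyl (2R,4R)-4-bromo-2-[(1S,3S,4S)-3-bromo-4-chloro-4-methylcyclohexyl]-2,5-dihydroxy-5-methylhexanoate F4. Acid-catalysed lactonisation by the tertiary hydroxyl (camphorsulfonic acid, toluene, 60 °C) comes back to lactone 21.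

**3. Step 15.** Methylenation may stay incomplete at the hindered lactone carbonyl flanked by a quaternary carbon, and the enol ether may be lost by hydrolysis during isolation. The fallback sets out from lactone 22 and builds the exocyclic alkene by addition and elimination. MeLi (1.1 equiv) in THF at −78 °C should give the methyl lactol (3R,5R)-5-bromo-3-[(1S,3S,4S)-3-bromo-4-chloro-4-methylcyclohexyl]-2,6,6-trimethyl-3-[(trimethylsilyl)oxy]oxan-2-ol F5, as an anomeric mixture. Trifluoroacetic anhydride and pyridine in CH2Cl2 at 0 °C convert it into the anomeric trifluoroacetate F6. F6 is not isolated and loses trifluoroacetate with a proton of the methyl group, the only β-hydrogens available. This comes back to enol ether 23.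

## Further compounds

F1 | step 9 | tert-butyl [(2E,6S,7S)-7-bromo-6-chloro-6-methyl-2-(3-methylbut-2-en-1-yl)-8-{[(4-nitrophenyl)sulfonyl]oxy}oct-2-en-1-yl] carbonate | CC(C)(C)OC(=O)OC/C(CC=C(C)C)=C/CC[C@](C)(Cl)[C@@H](Br)COS(=O)(=O)c1ccc(cc1)[N+](=O)[O-]
F2 | step 13 | methyl (2R)-2-[(1S,3S,4S)-3-bromo-4-chloro-4-methylcyclohexyl]-2-hydroxy-5-methylhex-4-enoate | COC(=O)[C@@](O)(CC=C(C)C)[C@H]1CC[C@](C)(Cl)[C@@H](Br)C1
F3 | step 13 | methyl (2R)-2-[(1S,3S,4S)-3-bromo-4-chloro-4-methylcyclohexyl]-3-[(2S)-3,3-dimethyloxiran-2-yl]-2-hydroxypropanoate | COC(=O)[C@@](O)(C[C@@H]1OC1(C)C)[C@H]1CC[C@](C)(Cl)[C@@H](Br)C1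
F4 | step 13 | methyl (2R,4R)-4-bromo-2-[(1S,3S,4S)-3-bromo-4-chloro-4-methylcyclohexyl]-2,5-dihydroxy-5-methylhexanoate | COC(=O)[C@@](O)(C[C@@H](Br)C(C)(C)O)[C@H]1CC[C@](C)(Cl)[C@@H](Br)C1
F5 | step 15 | (3R,5R)-5-bromo-3-[(1S,3S,4S)-3-bromo-4-chloro-4-methylcyclohexyl]-2,6,6-trimethyl-3-[(trimethylsilyl)oxy]oxan-2-ol | CC1(O)OC(C)(C)[C@H](Br)C[C@@]1(O[Si](C)(C)C)[C@H]1CC[C@](C)(Cl)[C@@H](Br)C1
F6 | step 15 | (3R,5R)-5-bromo-3-[(1S,3S,4S)-3-bromo-4-chloro-4-methylcyclohexyl]-2,6,6-trimethyl-3-[(trimethylsilyl)oxy]oxan-2-yl trifluoroacetate | CC1(OC(=O)C(F)(F)F)OC(C)(C)[C@H](Br)C[C@@]1(O[Si](C)(C)C)[C@H]1CC[C@](C)(Cl)[C@@H](Br)C1
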